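**Strategy**

Everything rests on disconnecting the C3–C4 bond of the oxolane ring, which joins the carbon bearing CH2OH to the carbon bearing the 4-hydroxy-3-methoxybenzyl arm. Each of these two carbons carries one exocyclic CH2 arm and one ring C–O arm, so each is the central carbon of a 2-substituted allyl unit. The precursor is therefore an enantiopure bis(2-substituted allyl) ether, and ring-closing olefin metathesis unites its two like-polarised alkene carbons in one operation to a tetrasubstituted 2,5-dihydrofuran. Hydrogenation from the face opposite the C2 aryl group then gives the all-cis oxolane. The two dihydrobenzofurans come from catalyst-controlled carbene C–H insertions.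

Key step: step 11

Remark: the oxolane of the target is read as 2,3-cis-3,4-cis (2R,3R,4R), the inner dihydrobenzofuran as (2R,3S) and the outer one as (2S,3R).

Assumption: Rh2(S-PTTL)4 is taken to give the (2R)-dihydrobenzofuran from this class of aryldiazoacetates and Rh2(R-PTTL)4 the (2S) series; if the sense proves opposite, the two catalyst antipodes are exchanged.

**Route**

Step 1
Reactants: 1 5-iodovanillin; 2 4-(benzyloxy)-3-methoxybenzyl alcohol
Product: 3 4-{[4-(benzyloxy)-3-methoxybenzyl]oxy}-3-iodo-5-methoxybenzaldehyde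
Conditions: PPh3, DIAD, THF, 0 °C → rt
Reagents that add atoms: none
Why: Mitsunobu etherification, in which the acidic phenol of 1 is alkylated by the primary benzylic alkoxyphosphonium ion of 2 under neutral conditions and no stereocentre is formed.

Step 2
Reactants: 3 aryl iodide aldehyde; 4 ethyl diazoacetate
Product: 5 ethyl 2-(2-{[4-(benzyloxy)-3-methoxybenzyl]oxy}-5-formyl-3-methoxyphenyl)-2-diazoacetate
Conditions: Pd(PPh3)4 (5 mol %), Ag2CO3 (0.5 equiv), Et3N, toluene, rt
Reagents that add atoms: none
Why: Palladium-catalysed cross-coupling of an aryl iodide with the C–H bond of an acceptor diazo compound, which keeps the diazo group and runs at room temperature with a mild base so that the aldehyde and benzyl ethers are untouched.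

Step 3
Reactants: 5 aryldiazoacetate
Product: 7 ethyl (2S,3S)-2-[4-(benzyloxy)-3-methoxyphenyl]-5-formyl-7-methoxy-2,3-dihydro-1-benzofuran-3-carboxylate (trans), via cis ester 6 (not isolated)
Conditions: Rh2(R-PTTL)4 [dirhodium tetrakis(N-phthaloyl-(R)-tert-leucinate)] (1 mol %), toluene, −60 °C; then NaOEt (0.2 equiv), EtOH, 0 °C → rt
Reagents that add atoms: none
Why: Dirhodium-carbene intramolecular 1,5 C–H insertion into the electron-rich benzylic ether methylene closes the dihydrobenzofuran, the chiral carboxylate ligands selecting one enantiotopic C–H bond and so fixing C2 as S in the kinetic cis ester, after which ethoxide epimerises only the ester-bearing C3 to the more stable trans isomer.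

Step 4
Reactants: 7 trans dihydrobenzofuran aldehyde
Product: 8 ethyl (2S,3S)-2-[4-(benzyloxy)-3-methoxyphenyl]-5-(hydroxymethyl)-7-methoxy-2,3-dihydro-1-benzofuran-3-carboxylate
Conditions: NaBH4, EtOH/THF, 0 °C
Reagents that add atoms: none
Why: Chemoselective borohydride reduction of the aryl aldehyde in the presence of the ethyl ester, with no stereocentre touched.

Step 5
Reactants: 9 1-(benzyloxy)-4-bromo-2-methoxybenzene; 10 3-chloro-2-(chloromethyl)prop-1-ene
Product: 12 1-(benzyloxy)-4-[2-(chloromethyl)prop-2-en-1-yl]-2-methoxybenzene, via aryl Grignard reagent 11 (not isolated)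
Conditions: Mg, THF, reflux; then 10 (3 equiv), CuI (5 mol %), THF, −20 → 0 °C
Reagents that add atoms: none
Why: Copper-catalysed allylic substitution of an aryl Grignard reagent on the symmetrical bis-allylic dichloride, where SN2 and SN2' paths give the same product and excess dichloride enforces mono-substitution.

Step 6
Reactants: 13 2,3-dibromoprop-1-ene; 14 benzyl alcohol
Product: 15 benzyl 2-bromoprop-2-en-1-yl ether
Conditions: NaH, THF, 0 °C → rt
Reagents that add atoms: none
Why: Williamson ether synthesis at the allylic bromide, the vinylic bromide being inert to alkoxide.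

Step 7
Reactants: 1 5-iodovanillin
Product: 16 3-iodo-5-methoxy-4-[(triisopropylsilyl)oxy]benzaldehyde
Conditions: TIPSOTf, 2,6-lutidine, CH2Cl2, 0 °C
Reagents that add atoms: triisopropylsilyl trifluoromethanesulfonate, CC(C)[Si](C(C)C)(C(C)C)OS(=O)(=O)C(F)(F)F
Why: Silyl triflate/lutidine silylation of the hindered phenol gives a bulky aryl silyl ether that withstands the organolithium and hydride-base steps that follow.

Step 8
Reactants: 15 benzyl 2-bromoallyl ether; 16 silyl-protected iodoaldehyde
Product: 18 racemic 2-[(benzyloxy)methyl]-1-{3-iodo-5-methoxy-4-[(triisopropylsilyl)oxy]phenyl}prop-2-en-1-ol, via 2-lithioallyl benzyl ether 17 (not isolated)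
Conditions: 15, t-BuLi (2 equiv), Et2O, −78 °C; then 16, −78 °C; aq. NH4Cl
Reagents that add atoms: none
Why: Bromine–lithium exchange gives the alkenyllithium, whose 1,2-addition to the aldehyde at −78 °C is faster than exchange with the aryl iodide and gives the racemic carbinol.

Step 9
Reactants: 18 racemic allylic alcohol
Product: 19 (1S)-2-[(benzyloxy)methyl]-1-{3-iodo-5-methoxy-4-[(triisopropylsilyl)oxy]phenyl}prop-2-en-1-ol
Conditions: Ti(OiPr)4 (10 mol %), D-(−)-diisopropyl tartrate (15 mol %), t-BuOOH (0.6 equiv), 4 Å MS, CH2Cl2, −20 °C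
Reagents that add atoms: none
Why: Sharpless kinetic resolution, in which the D-(−)-tartrate catalyst epoxidises the (R)-enantiomer of this 2-substituted secondary allylic alcohol much faster, so that the (S)-alcohol, whose carbinol carbon becomes C2 of the oxolane, is recovered.

Step 10
Reactants: 19 (S)-allylic alcohol; 12 2-(arylmethyl)allyl chloride
Product: 20 1-(benzyloxy)-4-{2-[({(1S)-2-[(benzyloxy)methyl]-1-[3-iodo-5-methoxy-4-(triisopropylsilyloxy)phenyl]prop-2-en-1-yl}oxy)methyl]prop-2-en-1-yl}-2-methoxybenzene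
Conditions: NaH, Bu4NI (cat.), THF/DMF, 0 °C → rt
Reagents that add atoms: none
Why: Williamson etherification of the secondary alkoxide with the allylic chloride under iodide catalysis, which does not touch the carbinol stereocentre.

Step 11
Reactants: 20 bis(2-substituted allyl) ether
Product: 21 (2S)-4-[4-(benzyloxy)-3-methoxybenzyl]-3-[(benzyloxy)methyl]-2-[3-iodo-5-methoxy-4-(triisopropylsilyloxy)phenyl]-2,5-dihydrofuran
Conditions: RuCl2[1,3-bis(2-methylphenyl)imidazolidin-2-ylidene](=CH-C6H4-2-OiPr) (Stewart–Grubbs catalyst, 5–10 mol %), toluene (0.005 M), 80 °C, argon sparge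
Reagents that add atoms: none
Why: Ring-closing olefin metathesis by the Chauvin mechanism: the ruthenium alkylidene exchanges with one 1,1-disubstituted alkene, the resulting disubstituted alkylidene engages the second alkene intramolecularly through a ruthenacyclobutane, and cycloreversion releases the C3=C4 double bond and, after turnover, ethylene. The closest known reaction type is ring-closing metathesis of dimethallyl ethers, amides and malonates to tetrasubstituted five-membered cycloalkenes with ruthenium catalysts carrying N-(2-methylphenyl) carbene ligands. The five-membered oxacycle is closed at the two internal olefinic carbons, so both new sp2 carbons lie in the ring and neither the allylic C–O bonds nor the C2 stereocentre take part. No stereocentre is created here; C3 and C4 are set in step 12, where hydrogen is delivered to the face opposite the C2 aryl group, which is why the alkene is placed between exactly these two carbons. The step needs ring closure to win over acyclic diene oligomerisation and double-bond migration, which is secured by the five-membered ring size, by the reluctance of 1,1-disubstituted alkenes to homodimerise, by high dilution and by sweeping out ethylene.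

Step 12
Reactants: 21 tetrasubstituted 2,5-dihydrofuran
Product: 22 (2R,3R,4R)-4-[4-(benzyloxy)-3-methoxybenzyl]-3-[(benzyloxy)methyl]-2-[3-iodo-5-methoxy-4-(triisopropylsilyloxy)phenyl]oxolane (all-cis)
Conditions: H2 (1 atm), [Ir(cod)(PCy3)(py)]PF6 (10 mol %), CH2Cl2, rt
Reagents that add atoms: none
Why: Homogeneous hydrogenation with the cationic iridium catalyst that reduces tetrasubstituted alkenes without cleaving aryl iodide or benzyl ethers, syn delivery of H2 to the face opposite the C2 aryl group placing both new substituents on the aryl face and so setting C3 and C4 (3R,4R, all-cis) under substrate control.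

Step 13
Reactants: 22 silyl-protected oxolane
Product: 23 4-{(2R,3R,4R)-4-[4-(benzyloxy)-3-methoxybenzyl]-3-[(benzyloxy)methyl]oxolan-2-yl}-2-iodo-6-methoxyphenol
Conditions: Bu4NF, THF, 0 °C
Reagents that add atoms: none
Why: Fluoride cleavage of the aryl silyl ether, driven by the Si–F bond strength and the phenoxide leaving group, with the ethers and the oxolane inert.

Step 14
Reactants: 8 dihydrobenzofuran benzylic alcohol; 23 iodophenol
Product: 24 ethyl (2S,3S)-2-[4-(benzyloxy)-3-methoxyphenyl]-5-[(4-{(2R,3R,4R)-4-[4-(benzyloxy)-3-methoxybenzyl]-3-[(benzyloxy)methyl]oxolan-2-yl}-2-iodo-6-methoxyphenoxy)methyl]-7-methoxy-2,3-dihydro-1-benzofuran-3-carboxylate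
Conditions: PPh3, DIAD, THF, 0 °C → rt
Reagents that add atoms: none
Why: Mitsunobu etherification joins the two halves, the phenol attacking the primary benzylic alkoxyphosphonium ion of 8 in a neutral process that leaves the base-sensitive ester untouched.

Step 15
Reactants: 24 aryl iodide; 4 ethyl diazoacetate
Product: 25 ethyl 2-diazo-2-[2-({(2S,3S)-2-[4-(benzyloxy)-3-methoxyphenyl]-3-(ethoxycarbonyl)-7-methoxy-2,3-dihydro-1-benzofuran-5-yl}methoxy)-5-{(2R,3R,4R)-4-[4-(benzyloxy)-3-methoxybenzyl]-3-[(benzyloxy)methyl]oxolan-2-yl}-3-methoxyphenyl]acetate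
Conditions: Pd(PPh3)4 (5 mol %), Ag2CO3 (0.5 equiv), Et3N, toluene, rt
Reagents that add atoms: none
Why: The same palladium-catalysed arylation of ethyl diazoacetate as in step 2, chosen because it installs the aryldiazoacetate without a strong base that could open the existing dihydrobenzofuran ester by elimination.

Step 16
Reactants: 25 aryldiazoacetate
Product: 27 bis(dihydrobenzofuran) diethyl ester with the inner ring (2R,3R)-trans and the outer ring (2S,3S)-trans, via cis ester 26 (not isolated)
Conditions: Rh2(S-PTTL)4 [dirhodium tetrakis(N-phthaloyl-(S)-tert-leucinate)] (1 mol %), toluene, −60 °C; then NaOEt (0.2 equiv), EtOH, 0 °C → rt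
Reagents that add atoms: none
Why: Dirhodium-carbene 1,5 C–H insertion into the benzylic ether methylene, now with the antipodal catalyst so that catalyst control fixes C2 of the new ring as R (the existing stereocentres are remote), followed by ethoxide epimerisation of the cis ester at C3 to the trans ester.

Step 17
Reactants: 27 diethyl ester
Product: 28 tri-O-benzyl triol (the target with both phenols and the oxolane CH2OH as benzyl ethers)
Conditions: LiAlH4, THF, 0 °C
Reagents that add atoms: none
Why: Hydride reduction of both ethyl esters to primary alcohols, under which the stereocentres alpha to the esters are not enolised.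

Step 18
Reactants: 28 tri-O-benzyl triol
Product: 29 target compound
Conditions: H2 (1 atm), 10% Pd/C, EtOAc/MeOH, rt
Reagents that add atoms: none
Why: Hydrogenolysis of the three O-benzyl groups over palladium at ambient pressure, stopped at full debenzylation before the slower cleavage of the cyclic benzylic C–O bonds can set in.

**Compound list**

1 | 5-iodovanillin (4-hydroxy-3-iodo-5-methoxybenzaldehyde) | O=Cc1cc(OC)c(O)c(I)c1 | starting material
2 | 4-(benzyloxy)-3-methoxybenzyl alcohol | OCc1ccc(OCc2ccccc2)c(OC)c1 | starting material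
3 | 4-{[4-(benzyloxy)-3-methoxybenzyl]oxy}-3-iodo-5-methoxybenzaldehyde | O=Cc1cc(OC)c(OCc2ccc(OCc3ccccc3)c(OC)c2)c(I)c1 | intermediate
4 | ethyl diazoacetate | CCOC(=O)C=[N+]=[N-] | starting material
5 | ethyl 2-(2-{[4-(benzyloxy)-3-methoxybenzyl]oxy}-5-formyl-3-methoxyphenyl)-2-diazoacetate | O=Cc1cc(OC)c(OCc2ccc(OCc3ccccc3)c(OC)c2)c(C(=[N+]=[N-])C(=O)OCC)c1 | intermediate
6 | ethyl (2S,3R)-2-[4-(benzyloxy)-3-methoxyphenyl]-5-formyl-7-methoxy-2,3-dihydro-1-benzofuran-3-carboxylate (cis) | O=Cc1cc(OC)c2c(c1)[C@@H](C(=O)OCC)[C@@H](c1ccc(OCc3ccccc3)c(OC)c1)O2 | intermediate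
7 | ethyl (2S,3S)-2-[4-(benzyloxy)-3-methoxyphenyl]-5-formyl-7-methoxy-2,3-dihydro-1-benzofuran-3-carboxylate (trans) | O=Cc1cc(OC)c2c(c1)[C@H](C(=O)OCC)[C@@H](c1ccc(OCc3ccccc3)c(OC)c1)O2 | intermediate
8 | ethyl (2S,3S)-2-[4-(benzyloxy)-3-methoxyphenyl]-5-(hydroxymethyl)-7-methoxy-2,3-dihydro-1-benzofuran-3-carboxylate | OCc1cc(OC)c2c(c1)[C@H](C(=O)OCC)[C@@H](c1ccc(OCc3ccccc3)c(OC)c1)O2 | intermediate
9 | 1-(benzyloxy)-4-bromo-2-methoxybenzene | Brc1ccc(OCc2ccccc2)c(OC)c1 | starting material
10 | 3-chloro-2-(chloromethyl)prop-1-ene | C=C(CCl)CCl | starting material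
11 | [4-(benzyloxy)-3-methoxyphenyl]magnesium bromide | Br[Mg]c1ccc(OCc2ccccc2)c(OC)c1 | intermediate
12 | 1-(benzyloxy)-4-[2-(chloromethyl)prop-2-en-1-yl]-2-methoxybenzene | C=C(CCl)Cc1ccc(OCc2ccccc2)c(OC)c1 | intermediate
13 | 2,3-dibromoprop-1-ene | C=C(Br)CBr | starting material
14 | benzyl alcohol | OCc1ccccc1 | starting material
15 | benzyl 2-bromoprop-2-en-1-yl ether | C=C(Br)COCc1ccccc1 | intermediate
16 | 3-iodo-5-methoxy-4-[(triisopropylsilyl)oxy]benzaldehyde | O=Cc1cc(OC)c(O[Si](C(C)C)(C(C)C)C(C)C)c(I)c1 | intermediate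
17 | [3-(benzyloxy)prop-1-en-2-yl]lithium | [Li]C(=C)COCc1ccccc1 | intermediate
18 | racemic 2-[(benzyloxy)methyl]-1-{3-iodo-5-methoxy-4-[(triisopropylsilyl)oxy]phenyl}prop-2-en-1-ol | OC(c1cc(OC)c(O[Si](C(C)C)(C(C)C)C(C)C)c(I)c1)C(=C)COCc1ccccc1 | intermediate
19 | (1S)-2-[(benzyloxy)methyl]-1-{3-iodo-5-methoxy-4-[(triisopropylsilyl)oxy]phenyl}prop-2-en-1-ol | O[C@@H](c1cc(OC)c(O[Si](C(C)C)(C(C)C)C(C)C)c(I)c1)C(=C)COCc1ccccc1 | intermediate
20 | 1-(benzyloxy)-4-{2-[({(1S)-2-[(benzyloxy)methyl]-1-[3-iodo-5-methoxy-4-(triisopropylsilyloxy)phenyl]prop-2-en-1-yl}oxy)methyl]prop-2-en-1-yl}-2-methoxybenzene | O(CC(=C)Cc1ccc(OCc2ccccc2)c(OC)c1)[C@@H](c1cc(OC)c(O[Si](C(C)C)(C(C)C)C(C)C)c(I)c1)C(=C)COCc1ccccc1 | intermediate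
21 | (2S)-4-[4-(benzyloxy)-3-methoxybenzyl]-3-[(benzyloxy)methyl]-2-[3-iodo-5-methoxy-4-(triisopropylsilyloxy)phenyl]-2,5-dihydrofuran | O1CC(Cc2ccc(OCc3ccccc3)c(OC)c2)=C(COCc2ccccc2)[C@@H]1c1cc(OC)c(O[Si](C(C)C)(C(C)C)C(C)C)c(I)c1 | intermediate
22 | (2R,3R,4R)-4-[4-(benzyloxy)-3-methoxybenzyl]-3-[(benzyloxy)methyl]-2-[3-iodo-5-methoxy-4-(triisopropylsilyloxy)phenyl]oxolane | COc1cc(C[C@H]2CO[C@@H](c3cc(OC)c(O[Si](C(C)C)(C(C)C)C(C)C)c(I)c3)[C@H]2COCc2ccccc2)ccc1OCc1ccccc1 | intermediate
23 | 4-{(2R,3R,4R)-4-[4-(benzyloxy)-3-methoxybenzyl]-3-[(benzyloxy)methyl]oxolan-2-yl}-2-iodo-6-methoxyphenol | COc1cc(C[C@H]2CO[C@@H](c3cc(OC)c(O)c(I)c3)[C@H]2COCc2ccccc2)ccc1OCc1ccccc1 | intermediate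
24 | ethyl (2S,3S)-2-[4-(benzyloxy)-3-methoxyphenyl]-5-[(4-{(2R,3R,4R)-4-[4-(benzyloxy)-3-methoxybenzyl]-3-[(benzyloxy)methyl]oxolan-2-yl}-2-iodo-6-methoxyphenoxy)methyl]-7-methoxy-2,3-dihydro-1-benzofuran-3-carboxylate | COc1cc(C[C@H]2CO[C@@H](c3cc(OC)c(OCc4cc(OC)c5c(c4)[C@H](C(=O)OCC)[C@@H](c4ccc(OCc6ccccc6)c(OC)c4)O5)c(I)c3)[C@H]2COCc2ccccc2)ccc1OCc1ccccc1 | intermediate
25 | aryldiazoacetate: compound 24 with the iodine replaced by C(=N2)CO2Et | COc1cc(C[C@H]2CO[C@@H](c3cc(OC)c(OCc4cc(OC)c5c(c4)[C@H](C(=O)OCC)[C@@H](c4ccc(OCc6ccccc6)c(OC)c4)O5)c(C(=[N+]=[N-])C(=O)OCC)c3)[C@H]2COCc2ccccc2)ccc1OCc1ccccc1 | intermediate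
26 | bis(dihydrobenzofuran) diethyl ester, inner ring (2R,3S)-cis, outer ring (2S,3S)-trans, oxolane (2R,3R,4R) | COc1cc(C[C@H]2CO[C@@H](c3cc(OC)c4c(c3)[C@H](C(=O)OCC)[C@H](c3cc(OC)c5c(c3)[C@H](C(=O)OCC)[C@@H](c3ccc(OCc6ccccc6)c(OC)c3)O5)O4)[C@H]2COCc2ccccc2)ccc1OCc1ccccc1 | intermediate
27 | bis(dihydrobenzofuran) diethyl ester, inner ring (2R,3R)-trans, outer ring (2S,3S)-trans, oxolane (2R,3R,4R) | COc1cc(C[C@H]2CO[C@@H](c3cc(OC)c4c(c3)[C@@H](C(=O)OCC)[C@H](c3cc(OC)c5c(c3)[C@H](C(=O)OCC)[C@@H](c3ccc(OCc6ccccc6)c(OC)c3)O5)O4)[C@H]2COCc2ccccc2)ccc1OCc1ccccc1 | intermediate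
28 | tri-O-benzyl triol: the target with both phenols and the oxolane CH2OH as benzyl ethers | COc1cc(C[C@H]2CO[C@@H](c3cc(OC)c4c(c3)[C@@H](CO)[C@H](c3cc(OC)c5c(c3)[C@H](CO)[C@@H](c3ccc(OCc6ccccc6)c(OC)c3)O5)O4)[C@H]2COCc2ccccc2)ccc1OCc1ccccc1 | intermediate
29 | target: oxolane (2R,3R,4R) all-cis, inner dihydrobenzofuran (2R,3S), outer dihydrobenzofuran (2S,3R) | COc1cc(C[C@H]2CO[C@@H](c3cc(OC)c4c(c3)[C@@H](CO)[C@H](c3cc(OC)c5c(c3)[C@H](CO)[C@@H](c3ccc(O)c(OC)c3)O5)O4)[C@H]2CO)ccc1O | target

**Step count and risks**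

Total step count: 18. Longest linear sequence: 12 steps (steps 7–18 from 5-iodovanillin; equally steps 6 and 8–18).

Steps most likely to fail:

Step 11 (key step). The catalyst may load only slowly onto either hindered 1,1-disubstituted alkene and decompose before the ruthenacyclobutane leading to the tetrasubstituted alkene forms, or ruthenium hydrides from that decomposition may migrate the double bonds. The fallback sets out from 20 and comes back at 21. Oxidative cleavage of both methylidene groups (OsO4 cat., NaIO4, 2,6-lutidine, dioxane/water) would give the 3-oxa-1,5-diketone F1. Intramolecular McMurry coupling (TiCl4, Zn, pyridine, THF, reflux) would then unite the two carbonyl carbons to the same C3=C4 bond. The pyridine buffer is there to limit epimerisation next to the ketone.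

Step 12. The two faces of the nearly flat dihydrofuran may be discriminated poorly, or iridium hydride may move the double bond into an enol ether position before reduction, eroding the configuration at C3 and C4 and, through the C2=C3 isomer, at C2. The fallback sets out from 21 and comes back at 22. It gives up substrate control for catalyst control: asymmetric hydrogenation of the tetrasubstituted alkene with an enantiopure iridium phosphine–oxazoline complex, [Ir(cod)((S)-tBu-PHOX)][B(3,5-(CF3)2C6H3)4] or its antipode (H2 50 bar, CH2Cl2). The antipode used is the one whose own face preference matches delivery anti to the aryl group. No new compound is made.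

Step 15. Oxidative addition into the hindered ortho-alkoxy aryl iodide may be slow, so that palladium-carbene dimerisation of ethyl diazoacetate consumes the reagent first. The fallback sets out from 24 and comes back at 25. Negishi coupling of 24 with the Reformatsky reagent BrZnCH2CO2Et (Pd(dba)2, XPhos, THF, 60 °C) would give the arylacetate F2. Regitz diazo transfer to its doubly activated methylene (4-acetamidobenzenesulfonyl azide, DBU, MeCN, 0 °C) would then give 25.

**Further compounds**

F1 | step 11 | (S)-1-(benzyloxy)-3-{3-[4-(benzyloxy)-3-methoxyphenyl]-2-oxopropoxy}-3-[3-iodo-5-methoxy-4-(triisopropylsilyloxy)phenyl]propan-2-one | O(CC(=O)Cc1ccc(OCc2ccccc2)c(OC)c1)[C@@H](c1cc(OC)c(O[Si](C(C)C)(C(C)C)C(C)C)c(I)c1)C(=O)COCc1ccccc1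
F0 | step 12 | none | none
F2 | step 15 | arylacetate: compound 24 with the iodine replaced by CH2CO2Et | COc1cc(C[C@H]2CO[C@@H](c3cc(OC)c(OCc4cc(OC)c5c(c4)[C@H](C(=O)OCC)[C@@H](c4ccc(OCc6ccccc6)c(OC)c4)O5)c(CC(=O)OCC)c3)[C@H]2COCc2ccccc2)ccc1OCc1ccccc1
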